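**Plan**

- Retrosynthesis cuts the two ring–CH2–ring bonds (ring B–CH2–ring C first, then ring A–CH2–ring B), then the butyryl C–C bond on ring A, then ring A itself. Ring A is the gem-dimethyl triketone ring, ring B the central butyrylphloroglucinol, ring C the methoxy-bearing end ring.
- Ring A is not built as a six-membered ring. 3-Ethoxy-4,4-dimethylcyclobutenone (dimethylketene + ethoxyacetylene) is enlarged by the two carbons of a second ethoxyacetylene through 4π opening, [2+2], 4π opening and 6π closure.
- Enabling feature: in ring A the quaternary C(CH3)2 carbon lies between the ring C=O carbon and an enol C–O carbon of a 1,3,5-trioxygenated carbocycle. Closure of a ketene carbon onto a Me2C= terminus gives this non-aromatisable dienone directly at the right oxidation level.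
- Forward order: ring A (steps 1–4), CH2 bridge to ring B by Mannich base and quinone methide (steps 5–6), then the second CH2 bridge to ring C (steps 7–9). Rings B and C stay aromatic throughout.
- Stereochemistry: the target has no stereocentre and no stereogenic double bond, so nothing needs to be controlled.

Key step: step 2

Remark: the target is one of several rapidly interconverting enol tautomers; every triketone ring is written in the tautomer of the target SMILES. Compound 14 (the antioxidant 2,4,6-trihydroxybutyrophenone) and ethoxyacetylene are taken as purchasable.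

**Route**

Step 1
Reactants: 1 isobutyryl chloride; 2 ethoxyacetylene
Product: 4 3-ethoxy-4,4-dimethylcyclobut-2-en-1-one, via dimethylketene 3 (not isolated)
Conditions: Et3N, Et2O, 0 °C to rt, excess 2
Reagents that add atoms: none
Why: Dehydrochlorination gives dimethylketene, which should undergo the known ketene–ynol ether [2+2] cycloaddition, the nucleophilic CH terminus of ethoxyacetylene bonding to the ketene carbonyl carbon to fix the 3-ethoxy regiochemistry.

Step 2
Reactants: 4 3-ethoxy-4,4-dimethylcyclobut-2-en-1-one; 2 ethoxyacetylene
Product: 8 3,5-diethoxy-6,6-dimethylcyclohexa-2,4-dien-1-one, via vinylketene 5 (not isolated), via 4-alkenylcyclobutenone 6 (not isolated), via dienylketene 7 (not isolated)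
Conditions: 2 (4 equiv), PhMe, sealed tube, 100–110 °C
Reagents that add atoms: none
Why: Proposed new method: heating should open 4 by 4π-electrocyclic cleavage of the C1–C4 bond to the vinylketene 5, whose ketene C=C undergoes regioselective [2+2] cycloaddition with ethoxyacetylene (CH terminus to the ketene carbonyl carbon) to give 6; a second 4π opening gives the dienylketene 7, and the six-membered ring closes by thermal disrotatory 6π-electrocyclization between the ketene carbon and the Me2C= terminus, so the four-membered ring is enlarged by the two alkyne carbons. The closest known reaction type is the Danheiser benzannulation of cyclobutenones with alkoxy- and siloxyacetylenes, together with the thermal reclosure of dienylketenes to 6,6-disubstituted cyclohexa-2,4-dienones; what is untested is the combination of a 3-alkoxy donor with a blocked 4,4-dimethyl terminus in the cyclobutenone. Because the closing terminus is quaternary, the usual tautomerization to a phenol cannot occur and the cascade should stop at the dienone, which already carries the 1,3,5-oxygen pattern and oxidation level of ring A. No stereocentre is formed. The step needs the right regiochemistry in the [2+2] event, which the polarization of the ynol ether and the ketene secures, and it needs trapping of 5 to outrun its 1,5-hydrogen shift and the retro-ene decay of the alkyne, which the excess of 2 and the moderate temperature should secure; the reversible opening of 6 lets the isomer with ketene and alkenyl arms cis be drained by the 6π closure.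

Step 3
Reactants: 8 3,5-diethoxy-6,6-dimethylcyclohexa-2,4-dien-1-one
Product: 9 filicinic acid (3,5-dihydroxy-4,4-dimethylcyclohexa-2,5-dien-1-one)
Conditions: 2 M aq. HCl, THF, 60 °C
Reagents that add atoms: water, O
Why: Both ethoxy groups are vinylogous ester enol ethers, so acid-catalysed enol ether hydrolysis should release the cyclic trione as its stable enol.

Step 4
Reactants: 9 filicinic acid; 10 butyric acid
Product: 12 butyrylfilicinic acid (2-butanoyl-3,5-dihydroxy-4,4-dimethylcyclohexa-2,5-dien-1-one), via enol butyrate 11 (not isolated)
Conditions: DCC (1.05 equiv), DMAP, CH2Cl2/MeCN, 0 °C to rt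
Reagents that add atoms: none
Why: Steglich-type O-acylation of the cyclic 1,3-dione followed by DMAP-catalysed O-to-C acyl migration is the standard entry to 2-acyl-1,3-diones; the two ring CH positions are equivalent and the first acyl group deactivates the second.

Step 5
Reactants: 12 butyrylfilicinic acid
Product: 13 2-butanoyl-6-[(dimethylamino)methyl]-3,5-dihydroxy-4,4-dimethylcyclohexa-2,5-dien-1-one
Conditions: CH2(NMe2)2 (1.1 equiv), CH2Cl2, 0 °C to rt
Reagents that add atoms: N,N,N',N'-tetramethylmethanediamine, CN(C)CN(C)C
Why: Mannich reaction; the acidic triketone protonates the aminal to the iminium ion, which is taken up by the only unsubstituted nucleophilic ring carbon.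

Step 6
Reactants: 13 ring A Mannich base; 14 1-(2,4,6-trihydroxyphenyl)butan-1-one
Product: 16 ring A–CH2–ring B dimer 2-butanoyl-6-[(3-butanoyl-2,4,6-trihydroxyphenyl)methyl]-3,5-dihydroxy-4,4-dimethylcyclohexa-2,5-dien-1-one, via methylidene trione 15 (not isolated)
Conditions: 14 (3 equiv), 1,4-dioxane, 80 °C, N2 stream
Reagents that add atoms: none
Why: Thermal retro-Michael loss of dimethylamine from the β-aminoketone gives the methylidene trione, which should be trapped by Friedel–Crafts-type Michael addition of the phloroglucinol carbon; the two free positions of 14 are equivalent and its excess limits double alkylation.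

Step 7
Reactants: 16 ring A–CH2–ring B dimer
Product: 17 2-butanoyl-6-({3-butanoyl-5-[(dimethylamino)methyl]-2,4,6-trihydroxyphenyl}methyl)-3,5-dihydroxy-4,4-dimethylcyclohexa-2,5-dien-1-one
Conditions: CH2(NMe2)2 (1.1 equiv), THF/CH2Cl2, 0 °C to rt
Reagents that add atoms: N,N,N',N'-tetramethylmethanediamine, CN(C)CN(C)C
Why: Mannich reaction at the single remaining nucleophilic carbon, the ring B CH flanked by two hydroxyl groups; mild, non-basic conditions should leave the existing methylene bridge untouched.

Step 8
Reactants: 14 1-(2,4,6-trihydroxyphenyl)butan-1-one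
Product: 18 1-(2,6-dihydroxy-4-methoxyphenyl)butan-1-one
Conditions: Me2SO4 (1.0 equiv), K2CO3 (1.0 equiv), acetone, rt
Reagents that add atoms: dimethyl sulfate, COS(=O)(=O)OC
Why: Williamson ether synthesis; the 4-hydroxyl para to the ketone is the most acidic and is not chelated to the carbonyl, so it should be methylated first.

Step 9
Reactants: 17 dimer Mannich base; 18 1-(2,6-dihydroxy-4-methoxyphenyl)butan-1-one
Product: 20 target trimer CNP0178590.0, via ring B quinone methide 19 (not isolated)
Conditions: 18 (3 equiv), 1,4-dioxane, 100 °C, N2 stream
Reagents that add atoms: none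
Why: The acidic ring A enol protonates the amine, so warming should expel dimethylamine to the ortho-quinone methide, which undergoes Friedel–Crafts-type Michael addition by one of the two equivalent free carbons of 18 (between OH and OMe); excess 18 suppresses double alkylation.

**Compound list**

1 | isobutyryl chloride | CC(C)C(=O)Cl | starting material
2 | ethoxyacetylene | CCOC#C | starting material
3 | dimethylketene (not isolated) | CC(C)=C=O | intermediate
4 | 3-ethoxy-4,4-dimethylcyclobut-2-en-1-one | CCOC1=CC(=O)C1(C)C | intermediate
5 | 3-ethoxy-4-methylpenta-1,3-dien-1-one, vinylketene (not isolated) | O=C=CC(OCC)=C(C)C | intermediate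
6 | 3-ethoxy-4-(1-ethoxy-2-methylprop-1-en-1-yl)cyclobut-2-en-1-one (not isolated) | CCOC1=CC(=O)C1C(OCC)=C(C)C | intermediate
7 | 3,5-diethoxy-6-methylhepta-1,3,5-trien-1-one, dienylketene with ketene and alkenyl arms cis on the central C=C (not isolated) | O=C=C/C(OCC)=C\C(OCC)=C(C)C | intermediate
8 | 3,5-diethoxy-6,6-dimethylcyclohexa-2,4-dien-1-one | CCOC1=CC(=O)C(C)(C)C(OCC)=C1 | intermediate
9 | filicinic acid, 3,5-dihydroxy-4,4-dimethylcyclohexa-2,5-dien-1-one | CC1(C)C(O)=CC(=O)C=C1O | intermediate
10 | butyric acid | CCCC(=O)O | starting material
11 | 5-hydroxy-6,6-dimethyl-3-oxocyclohexa-1,4-dien-1-yl butanoate, enol butyrate (not isolated) | CCCC(=O)OC1=CC(=O)C=C(O)C1(C)C | intermediate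
12 | butyrylfilicinic acid, 2-butanoyl-3,5-dihydroxy-4,4-dimethylcyclohexa-2,5-dien-1-one | CCCC(=O)C1=C(O)C(C)(C)C(O)=CC1=O | intermediate
13 | 2-butanoyl-6-[(dimethylamino)methyl]-3,5-dihydroxy-4,4-dimethylcyclohexa-2,5-dien-1-one | CCCC(=O)C1=C(O)C(C)(C)C(O)=C(CN(C)C)C1=O | intermediate
14 | 1-(2,4,6-trihydroxyphenyl)butan-1-one | CCCC(=O)c1c(O)cc(O)cc1O | starting material
15 | 2-butanoyl-3-hydroxy-4,4-dimethyl-6-methylidenecyclohex-2-ene-1,5-dione (not isolated) | CCCC(=O)C1=C(O)C(C)(C)C(=O)C(=C)C1=O | intermediate
16 | 2-butanoyl-6-[(3-butanoyl-2,4,6-trihydroxyphenyl)methyl]-3,5-dihydroxy-4,4-dimethylcyclohexa-2,5-dien-1-one | CCCC(=O)C1=C(O)C(C)(C)C(O)=C(Cc2c(O)cc(O)c(C(=O)CCC)c2O)C1=O | intermediate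
17 | 2-butanoyl-6-({3-butanoyl-5-[(dimethylamino)methyl]-2,4,6-trihydroxyphenyl}methyl)-3,5-dihydroxy-4,4-dimethylcyclohexa-2,5-dien-1-one | CCCC(=O)C1=C(O)C(C)(C)C(O)=C(Cc2c(O)c(CN(C)C)c(O)c(C(=O)CCC)c2O)C1=O | intermediate
18 | 1-(2,6-dihydroxy-4-methoxyphenyl)butan-1-one | CCCC(=O)c1c(O)cc(OC)cc1O | intermediate
19 | ring B ortho-quinone methide of 17 after loss of dimethylamine (not isolated) | CCCC(=O)C1=C(O)C(C)(C)C(O)=C(CC2=C(O)C(=C)C(=O)C(C(=O)CCC)=C2O)C1=O | intermediate
20 | CNP0178590.0, ring A–CH2–ring B–CH2–ring C trimer | CCCC(=O)C1=C(O)C(C)(C)C(O)=C(Cc2c(O)c(Cc3c(OC)cc(O)c(C(=O)CCC)c3O)c(O)c(C(=O)CCC)c2O)C1=O | target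

**Step count and risks**

Total steps: 9. Longest linear sequence: 8 (steps 1–7 and 9); step 8 is a one-step side branch.

Steps most likely to fail:

1. Step 2 (proposed new method). The alkoxy-stabilised, gem-dimethyl cyclobutenone may open too slowly, so that retro-ene loss of ethylene from ethoxyacetylene or a 1,5-hydrogen shift of the vinylketene competes with the [2+2] trapping. Fallback by known chemistry: set out from 14 and carry out the classical dearomatising gem-dimethylation of the acylphloroglucinol (MeI, NaOMe, MeOH, 0 °C to rt), which gives butyrylfilicinic acid directly and comes back to the route at 12. This fallback makes no compound outside the list (F0).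

2. Step 9. Quinone methide formation on the aromatic ring B may need enough heat that the existing ring A–CH2–ring B bridge is scrambled by retro-Michael exchange, with loss of the A–B–C sequence. Fallback: change the order of union so that the last bridge is formed from the more reactive ring A electrophile. Set out from 18: Mannich reaction with CH2(NMe2)2 gives 1-{3-[(dimethylamino)methyl]-2,6-dihydroxy-4-methoxyphenyl}butan-1-one F1. Heating F1 with excess 14 gives the ring B–CH2–ring C dimer 1-{3-[(3-butanoyl-2,6-dihydroxy-4-methoxyphenyl)methyl]-2,4,6-trihydroxyphenyl}butan-1-one F2. F2 is then alkylated at its more nucleophilic ring B carbon (flanked by two hydroxyl groups) with the methylidene trione released from 13 at 80 °C, which comes back to the route at 20.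

3. Step 6. Over-alkylation of ring B and homocoupling of two ring A units after retro-Mannich release of the iminium ion may erode the mono-bridged dimer. Fallback: invert the roles of the partners. Set out from 14: Mannich reaction with one equivalent of CH2(NMe2)2 gives 1-{3-[(dimethylamino)methyl]-2,4,6-trihydroxyphenyl}butan-1-one F3. Heating F3 with 12, whose single free ring carbon is the strongest nucleophile present, should give the dimer and comes back to the route at 16.

**Further compounds**

F0 | step 2 | none | none
F1 | step 9 | 1-{3-[(dimethylamino)methyl]-2,6-dihydroxy-4-methoxyphenyl}butan-1-one | CCCC(=O)c1c(O)cc(OC)c(CN(C)C)c1O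
F2 | step 9 | 1-{3-[(3-butanoyl-2,6-dihydroxy-4-methoxyphenyl)methyl]-2,4,6-trihydroxyphenyl}butan-1-one | CCCC(=O)c1c(O)cc(O)c(Cc2c(OC)cc(O)c(C(=O)CCC)c2O)c1O
F3 | step 6 | 1-{3-[(dimethylamino)methyl]-2,4,6-trihydroxyphenyl}butan-1-one | CCCC(=O)c1c(O)cc(O)c(CN(C)C)c1O
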